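**Plan**
Numbering: cyclohexene C1 (bears the aroyl carbon C7), C2 (prenyl C1′–C2′=C3′), C3 (methyl), C4, C5, C6 (phenyl).
Retrosynthetic cuts, in order: C2′=C3′ (Wittig), C7–aryl (aryllithium on a lactone carbonyl), C4–H back to C4–O (enol triflate, ketone), then C1–C6 and C2–C3 together (Diels–Alder).
Enabling feature: C7 and C1′ sit on the adjacent ring atoms C1 and C2. C7(=O)–O–C2′–C1′ can therefore close with C1 and C2 into a six-membered lactone whose C1=C2 alkene is a cis dienophile. C1 is also the only stereocentre next to a carbonyl group.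
Forward order: the lactone ring is bought and the carbocycle is annulated onto it in step 2. The C4 oxygen is then exchanged for the C3=C4 alkene, the aryl nucleophile opens the lactone, and the freed C2′ alcohol is extended to the prenyl chain.
Stereochemistry: a chiral oxazaborolidinium Lewis acid selects the face. Diene geometry, the Z ring alkene and the endo mode give an all-cis C6/C1/C2/C3 array. C3 is later flattened, C2 and C6 are kept, and C1 is inverted by base equilibration of the aryl ketone.

Key step: step 2

Assumption: the (S)-diphenylprolinol-derived catalyst is taken to leave the C1-Si/C2-Si face of the bound lactone open, by analogy with the sense known for acrylate esters bound through the α-C–H···O mode; if the opposite sense is found, the equally available (R) catalyst is used and nothing else changes.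

Step 1
Reactants: 1 (E)-1-phenylpent-1-en-3-one
Product: 2 tert-butyl(dimethyl){[(1E,3Z)-1-phenylpenta-1,3-dien-3-yl]oxy}silane
Conditions: TBSOTf (1.2 equiv), Et3N (1.5 equiv), CH2Cl2, 0 °C
Reagents that add atoms: tert-butyldimethylsilyl triflate, CC(C)(C)[Si](C)(C)OS(=O)(=O)C(F)(F)F
Why: Soft enolisation (silyl triflate/amine silyl enol ether formation) can only remove a proton from the ethyl CH2, and the methyl group should settle cis to the silyloxy group and away from the styryl arm, giving the Z enol ether while the E styryl alkene stays untouched.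

Step 2
Reactants: 2 tert-butyl(dimethyl){[(1E,3Z)-1-phenylpenta-1,3-dien-3-yl]oxy}silane; 3 5,6-dihydro-2H-pyran-2-one
Product: 4 (4aR,5S,8S,8aR)-6-(tert-butyldimethylsilyloxy)-5-methyl-8-phenyl-3,4,4a,5,8,8a-hexahydro-1H-isochromen-1-one (cis-fused; C7, C1′, methyl and phenyl all on one face; C4=C5 silyl enol ether)
Conditions: (S)-o-tolyl-oxazaborolidine from (S)-α,α-diphenylprolinol (20 mol %), Tf2NH (17 mol %), 2 (1.5 equiv), CH2Cl2 (1 M), −40 → −10 °C
Reagents that add atoms: none
Why: The cationic boron binds the lactone carbonyl oxygen (supported by a C1–H···O contact to the catalyst oxygen), lowers the LUMO of the C1=C2 alkene and triggers a concerted, asynchronous [4+2] cycloaddition in which C2–C3 bonding runs ahead of C1–C6, the closest known reaction type being the oxazaborolidinium-catalysed enantioselective Diels–Alder reaction of 2-silyloxydienes with cyclic enones and α,β-unsaturated esters or lactones. The carbocycle C1–C6 closes by an intermolecular six-electron cycloaddition, suprafacial on both partners, and is thereby annulated onto the existing lactone ring. C1 and C2 come out cis because the ring alkene of 3 can only be Z, and C3 and C6 come out cis to each other because methyl and phenyl both occupy outside positions of the s-cis (1E,3Z)-diene. The endo approach, with C7 and C1′ under C5 and C4 of the diene and reinforced by Lewis acid coordination, ties the two pairs together and places all four substituents on one face. The absolute sense comes from the catalyst, whose aryl group should cover the C1-Re/C2-Re face so that 2 adds to the Si/Si face. Regiochemistry needs no outside control, since the silyloxy group on C4 makes the methyl-bearing terminus C3 the nucleophilic end and the phenyl group on C6 polarises the diene in the same direction, so C3 meets the β-carbon C2.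

Step 3
Reactants: 4 all-cis silyl enol ether adduct
Product: 5 (4aR,5S,8S,8aR)-5-methyl-8-phenyl-3,4,4a,7,8,8a-hexahydro-1H-isochromene-1,6(5H)-dione (cis-fused C4 keto lactone)
Conditions: 1 M HCl, THF, 0 °C
Reagents that add atoms: none
Why: Acid hydrolysis of a silyl enol ether (protonation at C5, loss of silicon to water) frees the C4 ketone under conditions that leave the lactone, C1, C2 and C6 untouched, and any drift at C3 is harmless because that centre is erased in step 4.

Step 4
Reactants: 5 cis-fused keto lactone
Product: 6 (4aS,8S,8aS)-5-methyl-1-oxo-8-phenyl-3,4,4a,7,8,8a-hexahydro-1H-isochromen-6-yl trifluoromethanesulfonate (C3=C4 enol triflate; same spatial arrangement at C1, C2 and C6 as in 5, the changed descriptors being a priority effect)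
Conditions: Tf2O (1.3 equiv), 2,6-di-tert-butyl-4-methylpyridine (1.5 equiv), CH2Cl2, 0 → 23 °C
Reagents that add atoms: triflic anhydride, O=S(=O)(OS(=O)(=O)C(F)(F)F)C(F)(F)F
Why: Enol triflate formation by O-triflation and proton loss should favour C3=C4 because this is the more substituted enol derivative, because cis-fused six–six ketones of this pattern enolise toward the ring-fusion side, and because flattening C3 removes the syn-axial methyl/C7 contact, while the lactone is inert to the reagent.

Step 5
Reactants: 6 C3=C4 enol triflate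
Product: 7 (4aS,8S,8aR)-5-methyl-8-phenyl-3,4,4a,7,8,8a-hexahydro-1H-isochromen-1-one (cis-fused lactone, phenyl cis to C7 and C1′, C3=C4 alkene)
Conditions: Pd(OAc)2 (5 mol %), PPh3 (10 mol %), HCO2H (2 equiv), n-Bu3N (3 equiv), DMF, 60 °C
Reagents that add atoms: none
Why: Palladium-catalysed formate reduction of an enol triflate (oxidative addition, decarboxylation of formate to Pd–H, reductive elimination) replaces OTf by H at C4 without moving the alkene or touching the lactone and the three stereocentres.

Step 6
Reactants: 8 3-hydroxy-4,5-dimethoxybenzaldehyde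
Product: 10 4,5-dimethoxybenzene-1,3-diol, via 3-hydroxy-4,5-dimethoxyphenyl formate 9 (not isolated)
Conditions: 30% H2O2 (1.3 equiv), H2SO4 (cat.), MeOH, 23 °C
Reagents that add atoms: hydrogen peroxide, OO
Why: In this acid-catalysed Dakin-type (Baeyer–Villiger) oxidation the electron-rich aryl group, pushed by the para methoxy group, migrates from carbon to oxygen, and the resulting formate is methanolysed in the same flask.

Step 7
Reactants: 10 4,5-dimethoxybenzene-1,3-diol
Product: 11 1,2-dimethoxy-3,5-bis(methoxymethoxy)benzene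
Conditions: MOMCl (2.6 equiv), i-Pr2NEt (3 equiv), CH2Cl2, 0 → 23 °C
Reagents that add atoms: chloromethyl methyl ether, COCCl
Why: Double O-alkylation of the phenols (acetal protection) masks both acidic hydrogens and installs the two strongest ortho-directing groups on either side of the future C7 attachment point.

Step 8
Reactants: 11 1,2-dimethoxy-3,5-bis(methoxymethoxy)benzene; 7 cis-fused alkene lactone
Product: 13 [2,6-bis(methoxymethoxy)-3,4-dimethoxyphenyl][(1R,2S,6S)-2-(2-hydroxyethyl)-3-methyl-6-phenylcyclohex-3-en-1-yl]methanone (aroyl, hydroxyethyl and phenyl all cis), via 2,6-bis(methoxymethoxy)-3,4-dimethoxyphenyllithium 12 (not isolated)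
Conditions: 11 (1.3 equiv), n-BuLi (1.25 equiv), THF, 0 °C; then 7, −78 → −30 °C; aq NH4Cl
Reagents that add atoms: none
Why: Directed ortho-metalation should take the hydrogen flanked by both OMOM groups, and acyl substitution on the lactone stops after one addition because the tetrahedral lithium alkoxide persists until the quench and the di-ortho-substituted ketone is too hindered to react again, with C1, C2 and C6 unchanged at low temperature.

Step 9
Reactants: 13 all-cis hydroxy ketone
Product: 14 [2,6-bis(methoxymethoxy)-3,4-dimethoxyphenyl][(1R,2S,6S)-3-methyl-2-(2-oxoethyl)-6-phenylcyclohex-3-en-1-yl]methanone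
Conditions: DMP (1.3 equiv), CH2Cl2, 0 → 23 °C
Reagents that add atoms: none
Why: Dess–Martin oxidation converts the primary C2′ alcohol into the aldehyde without affecting alkene, MOM ethers or ketone, and any cyclic hemiketal form of 13 should drain through its open tautomer.

Step 10
Reactants: 14 all-cis keto aldehyde
Product: 15 [2,6-bis(methoxymethoxy)-3,4-dimethoxyphenyl][(1R,2S,6S)-3-methyl-2-(3-methylbut-2-en-1-yl)-6-phenylcyclohex-3-en-1-yl]methanone
Conditions: i-PrPPh3I (1.5 equiv), n-BuLi (1.4 equiv), THF, 0 °C; then 14, −78 → 0 °C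
Reagents that add atoms: isopropyltriphenylphosphonium iodide, CC(C)[P+](c1ccccc1)(c1ccccc1)c1ccccc1.[I-]
Why: The Wittig reaction with the isopropylidene ylide should select the unhindered aldehyde over the shielded diortho-substituted aryl ketone and complete the prenyl chain, and partial base-induced drift at C1 would only anticipate step 11.

Step 11
Reactants: 15 all-cis prenyl ketone
Product: 17 [2,6-bis(methoxymethoxy)-3,4-dimethoxyphenyl][(1S,2S,6S)-3-methyl-2-(3-methylbut-2-en-1-yl)-6-phenylcyclohex-3-en-1-yl]methanone (aroyl trans to both prenyl and phenyl), via potassium enolate 16 (not isolated)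
Conditions: KOt-Bu (30 mol %), t-BuOH–THF, 40 °C; AcOH quench
Reagents that add atoms: none
Why: Base-mediated epimerisation α to a ketone through the C1=C7 enolate should move the isomer with an axial aroyl group to the one in which aroyl, phenyl and prenyl are all (pseudo)equatorial, only C1 being able to change because C2 and C6 carry no acidic hydrogen, and residual 15 can be separated and resubmitted.

Step 12
Reactants: 17 trans,trans bis-MOM ketone
Product: 18 (2,6-dihydroxy-3,4-dimethoxyphenyl)[(1S,2S,6S)-3-methyl-2-(3-methylbut-2-en-1-yl)-6-phenylcyclohex-3-en-1-yl]methanone (target)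
Conditions: conc. HCl (cat.), MeOH, 45 °C
Reagents that add atoms: none
Why: Acid-catalysed acetal exchange removes both MOM groups, which are especially labile ortho to the ketone, under conditions mild enough for the two trisubstituted alkenes, and C1 already has its more stable configuration.

**Compound list**
1 | (E)-1-phenylpent-1-en-3-one | CCC(=O)/C=C/c1ccccc1 | starting material
2 | tert-butyl(dimethyl){[(1E,3Z)-1-phenylpenta-1,3-dien-3-yl]oxy}silane | C/C=C(O[Si](C)(C)C(C)(C)C)/C=C/c1ccccc1 | intermediate
3 | 5,6-dihydro-2H-pyran-2-one | O=C1C=CCCO1 | starting material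
4 | (4aR,5S,8S,8aR)-6-(tert-butyldimethylsilyloxy)-5-methyl-8-phenyl-3,4,4a,5,8,8a-hexahydro-1H-isochromen-1-one | O=C1OCC[C@@H]2[C@H](C)C(O[Si](C)(C)C(C)(C)C)=C[C@H](c3ccccc3)[C@H]12 | intermediate
5 | (4aR,5S,8S,8aR)-5-methyl-8-phenyl-3,4,4a,7,8,8a-hexahydro-1H-isochromene-1,6(5H)-dione | O=C1OCC[C@@H]2[C@H](C)C(=O)C[C@H](c3ccccc3)[C@H]12 | intermediate
6 | (4aS,8S,8aS)-5-methyl-1-oxo-8-phenyl-3,4,4a,7,8,8a-hexahydro-1H-isochromen-6-yl trifluoromethanesulfonate | O=C1OCC[C@@H]2C(C)=C(OS(=O)(=O)C(F)(F)F)C[C@H](c3ccccc3)[C@H]12 | intermediate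
7 | (4aS,8S,8aR)-5-methyl-8-phenyl-3,4,4a,7,8,8a-hexahydro-1H-isochromen-1-one | O=C1OCC[C@@H]2C(C)=CC[C@H](c3ccccc3)[C@H]12 | intermediate
8 | 3-hydroxy-4,5-dimethoxybenzaldehyde | COc1cc(C=O)cc(O)c1OC | starting material
9 | 3-hydroxy-4,5-dimethoxyphenyl formate | COc1cc(OC=O)cc(O)c1OC | intermediate
10 | 4,5-dimethoxybenzene-1,3-diol | COc1cc(O)cc(O)c1OC | intermediate
11 | 1,2-dimethoxy-3,5-bis(methoxymethoxy)benzene | COCOc1cc(OC)c(OC)c(OCOC)c1 | intermediate
12 | 2,6-bis(methoxymethoxy)-3,4-dimethoxyphenyllithium | [Li]c1c(OCOC)cc(OC)c(OC)c1OCOC | intermediate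
13 | [2,6-bis(methoxymethoxy)-3,4-dimethoxyphenyl][(1R,2S,6S)-2-(2-hydroxyethyl)-3-methyl-6-phenylcyclohex-3-en-1-yl]methanone | COc1cc(OCOC)c(C(=O)[C@@H]2[C@H](CCO)C(C)=CC[C@@H]2c2ccccc2)c(OCOC)c1OC | intermediate
14 | [2,6-bis(methoxymethoxy)-3,4-dimethoxyphenyl][(1R,2S,6S)-3-methyl-2-(2-oxoethyl)-6-phenylcyclohex-3-en-1-yl]methanone | COc1cc(OCOC)c(C(=O)[C@@H]2[C@H](CC=O)C(C)=CC[C@@H]2c2ccccc2)c(OCOC)c1OC | intermediate
15 | [2,6-bis(methoxymethoxy)-3,4-dimethoxyphenyl][(1R,2S,6S)-3-methyl-2-(3-methylbut-2-en-1-yl)-6-phenylcyclohex-3-en-1-yl]methanone | COc1cc(OCOC)c(C(=O)[C@@H]2[C@H](CC=C(C)C)C(C)=CC[C@@H]2c2ccccc2)c(OCOC)c1OC | intermediate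
16 | potassium enolate of 15 and 17 (C1=C7, C2 and C6 unchanged) | COc1cc(OCOC)c(C([O-])=C2[C@H](CC=C(C)C)C(C)=CC[C@@H]2c2ccccc2)c(OCOC)c1OC.[K+] | intermediate
17 | [2,6-bis(methoxymethoxy)-3,4-dimethoxyphenyl][(1S,2S,6S)-3-methyl-2-(3-methylbut-2-en-1-yl)-6-phenylcyclohex-3-en-1-yl]methanone | COc1cc(OCOC)c(C(=O)[C@H]2[C@H](CC=C(C)C)C(C)=CC[C@@H]2c2ccccc2)c(OCOC)c1OC | intermediate
18 | (2,6-dihydroxy-3,4-dimethoxyphenyl)[(1S,2S,6S)-3-methyl-2-(3-methylbut-2-en-1-yl)-6-phenylcyclohex-3-en-1-yl]methanone | COc1cc(O)c(C(=O)[C@H]2[C@H](CC=C(C)C)C(C)=CC[C@@H]2c2ccccc2)c(O)c1OC | target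

Total step count: 12. Longest linear sequence: 10 (steps 1–5 and 8–12).

**Steps most likely to fail**

Step 2.
- What may go wrong: the β-substituted lactone may be activated too little for a diene substituted at both termini. The acidic catalyst may strip silicon from the diene faster than cycloaddition occurs. Face and endo discrimination may also erode at the temperature needed for turnover.
- Fallback: absolute control is given up in the cycloaddition and regained by resolution. Setting out from 2 and 3, a stoichiometric achiral aluminium Lewis acid mixture (AlBr3/AlMe3, toluene–CH2Cl2, −5 °C) is used. This promoter is established for sterically congested silyloxydiene/dienophile pairs. It should give the all-cis adduct as a racemate, that is 4 together with the mirror-image adduct ent-4 F1.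
- Hydrolysis as in step 3 gives 5 together with the mirror-image keto lactone ent-5 F2. The pair is separated by preparative chromatography on a chiral stationary phase, and the route is rejoined at 5.

Step 11.
- What may go wrong: deprotonation at C1 may be slow, because the developing enolate is pressed against phenyl, prenyl and the twisted aryl group. The equilibrium may also be less one-sided than expected.
- Fallback: C1 is inverted at the ester level, before the bulky aryl group is present, and the aryl group enters through an aldehyde. Setting out from 7, NaOMe in MeOH at reflux opens the lactone and equilibrates the small ester to methyl (1S,2S,6S)-2-(2-hydroxyethyl)-3-methyl-6-phenylcyclohex-3-ene-1-carboxylate F3. Remaining cis material should re-close to 7 and can be recycled.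
- Dess–Martin oxidation gives methyl (1S,2S,6S)-3-methyl-2-(2-oxoethyl)-6-phenylcyclohex-3-ene-1-carboxylate F4. The isopropylidene Wittig reaction then gives methyl (1S,2S,6S)-3-methyl-2-(3-methylbut-2-en-1-yl)-6-phenylcyclohex-3-ene-1-carboxylate F5.
- DIBAL-H at −78 °C gives (1S,2S,6S)-3-methyl-2-(3-methylbut-2-en-1-yl)-6-phenylcyclohex-3-ene-1-carbaldehyde F6. Addition of 12 gives the C7 carbinol (either configuration at C7) F7. A second Dess–Martin oxidation returns to the route at 17.

Step 4.
- What may go wrong: proton loss toward C5 may compete, which would give a regioisomeric enol triflate that cannot be recycled.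
- Fallback: regiocontrol is separated from triflation. Setting out from 5, Me3SiI/(Me3Si)2NH (CH2Cl2, −20 → 23 °C) forms the silyl enol ether under equilibrating conditions. This should give (4aS,8S,8aS)-5-methyl-8-phenyl-6-(trimethylsilyloxy)-3,4,4a,7,8,8a-hexahydro-1H-isochromen-1-one F8. It can be purified, and any other enol ether can be hydrolysed back to 5.
- CsF and PhNTf2 in DME then release the enolate at the defined position and trap it, and the route is rejoined at 6.

**Further compounds**
F1 | step 2 | (4aS,5R,8R,8aS)-6-(tert-butyldimethylsilyloxy)-5-methyl-8-phenyl-3,4,4a,5,8,8a-hexahydro-1H-isochromen-1-one (ent-4) | O=C1OCC[C@H]2[C@@H](C)C(O[Si](C)(C)C(C)(C)C)=C[C@@H](c3ccccc3)[C@@H]12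
F2 | step 2 | (4aS,5R,8R,8aS)-5-methyl-8-phenyl-3,4,4a,7,8,8a-hexahydro-1H-isochromene-1,6(5H)-dione (ent-5) | O=C1OCC[C@H]2[C@@H](C)C(=O)C[C@@H](c3ccccc3)[C@@H]12
F3 | step 11 | methyl (1S,2S,6S)-2-(2-hydroxyethyl)-3-methyl-6-phenylcyclohex-3-ene-1-carboxylate | COC(=O)[C@H]1[C@H](CCO)C(C)=CC[C@@H]1c1ccccc1
F4 | step 11 | methyl (1S,2S,6S)-3-methyl-2-(2-oxoethyl)-6-phenylcyclohex-3-ene-1-carboxylate | COC(=O)[C@H]1[C@H](CC=O)C(C)=CC[C@@H]1c1ccccc1
F5 | step 11 | methyl (1S,2S,6S)-3-methyl-2-(3-methylbut-2-en-1-yl)-6-phenylcyclohex-3-ene-1-carboxylate | COC(=O)[C@H]1[C@H](CC=C(C)C)C(C)=CC[C@@H]1c1ccccc1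
F6 | step 11 | (1S,2S,6S)-3-methyl-2-(3-methylbut-2-en-1-yl)-6-phenylcyclohex-3-ene-1-carbaldehyde | O=C[C@H]1[C@H](CC=C(C)C)C(C)=CC[C@@H]1c1ccccc1
F7 | step 11 | [2,6-bis(methoxymethoxy)-3,4-dimethoxyphenyl][(1S,2S,6S)-3-methyl-2-(3-methylbut-2-en-1-yl)-6-phenylcyclohex-3-en-1-yl]methanol (C7 undefined) | COc1cc(OCOC)c(C(O)[C@H]2[C@H](CC=C(C)C)C(C)=CC[C@@H]2c2ccccc2)c(OCOC)c1OC
F8 | step 4 | (4aS,8S,8aS)-5-methyl-8-phenyl-6-(trimethylsilyloxy)-3,4,4a,7,8,8a-hexahydro-1H-isochromen-1-one | O=C1OCC[C@@H]2C(C)=C(O[Si](C)(C)C)C[C@H](c3ccccc3)[C@H]12
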